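- Reckon the small remainder of Qa rather than the large conversion. Here are the flask, the earlier epsilon run and the questions:

in all of them: Qa 0.79 M; Qc 0.869 M
- epsilon: Qb 0.79 M; run made earlier
- flask: Qb 1.58 M; time 3.0 h

epsilon run (percent of the Qa charged)

| time / min | Qa / % | Qg / % |
|---|---|---|
| 10.0 | 32.2 | 7.2 |
| 20.0 | 25.6 | 3.8 |
| 25.0 | 24.8 | 3.7 |
| 40.0 | 23.6 | 2.9 |
| 50.0 | 22.3 | 3.0 |

(standard deviation of a reading: 0.5 percentage points)

- part of the Qa that has reacted at 3.0 h
- share of the unused Qe that is free and not bound as Qb, at 3.0 h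

- In the epsilon run Qa stands at 22.3 % after 50.0 min, so reacted over left gives odds of 3.48. Dividing by the Qb charge gives g = 4.41 L mol⁻¹, the conversion odds per mole of Qb.
- My assumption is that g holds while the Qc charge stays at 0.869 M, so the odds of reacted over left in a flask are g·[Qb], with [Qb] the Qb charge.
- The assumption carries weight: with no effect of Qb, the remainder in the flask is the epsilon reading, 9.8 percentage points above my figure.
- The choice of reading matters less: using 40.0 min instead of 50.0 min moves the remainder by 0.83 points.
- Time is the risk I leave uncounted, since Qa falls 2.5 points between 25.0 min and 50.0 min.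
- For the flask I therefore reckon 12.5 % left, so 87.5 % reacted. I give no figure for free Qe: the readings do not show bound Qe.
- The forecast says 95 % reacted, higher than my figure, and 10 % free, on the ground that “Doubling Qb removes much of that limit”.
- The flask gives 88.4 % reacted and 3.68 % free. Qa used stands at 88.4 % after 1.50 h and at 88.4 % after 30.0 h. Its odds per mole of Qb come to 4.80 L mol⁻¹, above g = 4.41 L mol⁻¹.

    Qa + Qe ⇌ Qf + Qg (K = 4.84, k = 3.11 L mol⁻¹ min⁻¹)
    Qe + Qf ⇌ Qb, settled at all times (K = 46.7 L mol⁻¹)
    Qf + Qc ⇌ Qh (K = 17500 L mol⁻¹, k = 11.6 L mol⁻¹ min⁻¹)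
    Qg ⇌ Qj (K = 26.0, k = 0.441 min⁻¹)
    Qc ⇌ Qd (K = 1.60, k = 2.49 min⁻¹)

- Now take the neighbour flask with 0.35 M of Qc. It has the same Qb charge, so g would give 87.5 % reacted, though that Qc lies outside what g holds fixed.
- The computed neighbour gives 77.0 % reacted, so its odds per mole of Qb are 2.12 L mol⁻¹, below g. Qc, the limiting reagent in that neighbour, stands unbound at 0.0064 % of its charge.

The numbers in the tables were generated by integration for substances that don't exist; the scatter is artificial.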